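## Retrosynthetic overview

- The glyceride ester C–O bond is made last, by opening (R)-glycidyl acetate with the free C20 acid. The side chain comes from an sp2–sp3 coupling of homoprenylmagnesium bromide with the C5 enol triflate of a cis-4a,8a-dimethyl-5-decalone.
- Key disconnection: the C4a methyl and the C5 ketone arise together from a C5→C4a 1,2-methyl shift in an oxidised 5-methyl-Δ4a(5)-octalin. This sets the second quaternary centre and the cis-dimethyl ring fusion.
- Ring B is closed by McMurry coupling of a 1,6-diketone carried on ring A.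
- Ring A comes from an organocatalytic Michael/aldol reaction of propanal with ethyl vinyl ketone, which sets C2. A vinyl cuprate (latent CO2H) and then an enolate alkylation set C1 and C8a by 1,2-induction.
- Order of ring formation: ring A, then ring B.

Assumption: the SMILES is read as the (2S)-3-acetoxy-2-hydroxypropyl ester of the (1S,2R,4aR,8aR) acid (cis-decalin; both angular methyls and the ester on one face, the C2 methyl on the other), and 5-chloropentan-2-one is bought as its ethylene ketal.

## Route

Step 1
Reactants: 1 propanal; 2 pent-1-en-3-one (ethyl vinyl ketone)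
Product: 4 (4R)-2,4-dimethylcyclohex-2-en-1-one, via Michael adduct 3 (not isolated)
Conditions: (S)-2-[methoxy(diphenyl)methyl]pyrrolidine (5 mol %), ethyl 3,4-dihydroxybenzoate (20 mol %), neat, 4 °C; then LiOH, i-PrOH, rt
Reagents that add atoms: none
Why: Enamine-catalysed asymmetric Michael addition, in which the (S)-diarylprolinol ether shields one enamine face and sets the methyl-bearing centre as R, is followed in the same flask by the only possible six-ring intramolecular aldol condensation, which keeps that centre as C4.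

Step 2
Reactants: 4 (4R)-2,4-dimethylcyclohex-2-en-1-one; 5 vinylmagnesium bromide
Product: 6 {[(3S,4R)-3-ethenyl-2,4-dimethylcyclohex-1-en-1-yl]oxy}trimethylsilane
Conditions: CuBr·SMe2 (10 mol %), LiCl, Me3SiCl, THF, −78 → −40 °C; Et3N, aq NaHCO3
Reagents that add atoms: chlorotrimethylsilane, C[Si](C)(C)Cl
Why: In this copper-catalysed 1,4-addition accelerated by Me3SiCl the vinyl group (a latent carboxyl) enters axially, anti to the C4 methyl (3,4-trans), and O-silylation stores the enolate regiospecifically as the tetrasubstituted enol ether.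

Step 3
Reactants: 7 2-(3-chloropropyl)-2-methyl-1,3-dioxolane
Product: 8 2-(3-iodopropyl)-2-methyl-1,3-dioxolane
Conditions: NaI, acetone, reflux
Reagents that add atoms: sodium iodide, [Na+].[I-]
Why: Finkelstein halide exchange is driven by precipitation of NaCl and involves no stereocentre.

Step 4
Reactants: 6 {[(3S,4R)-3-ethenyl-2,4-dimethylcyclohex-1-en-1-yl]oxy}trimethylsilane; 8 2-(3-iodopropyl)-2-methyl-1,3-dioxolane
Product: 11 (2R,3S,4R)-3-ethenyl-2,4-dimethyl-2-(4-oxopentyl)cyclohexan-1-one, via lithium enolate 9 (not isolated), via ketal ketone 10 (not isolated)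
Conditions: MeLi (1.05 equiv), THF, 0 °C; 8 (1.5 equiv), DMPU, −20 °C → rt; then 1 M HCl, THF, rt
Reagents that add atoms: water, O
Why: Regiospecific release of the lithium enolate from the silyl enol ether is followed by SN2 alkylation in which allylic 1,2-strain keeps the C3 vinyl axial, so the iodide attacks the opposite face and sets the quaternary C2 (methyl cis to vinyl), and the acidic work-up hydrolyses the ketal.

Step 5
Reactants: 11 (2R,3S,4R)-3-ethenyl-2,4-dimethyl-2-(4-oxopentyl)cyclohexan-1-one
Product: 12 (1S,2R,8aR)-1-ethenyl-2,5,8a-trimethyl-1,2,3,4,6,7,8,8a-octahydronaphthalene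
Conditions: TiCl3(DME)1.5, Zn–Cu couple, DME, reflux, slow addition of 11 (20 h)
Reagents that add atoms: none
Why: Intramolecular McMurry coupling of a 1,6-diketone under high dilution is well suited to hindered tetrasubstituted cyclohexenes, closes ring B, and leaves the vinyl group and the three stereocentres untouched.

Step 6
Reactants: 12 (1S,2R,8aR)-1-ethenyl-2,5,8a-trimethyl-1,2,3,4,6,7,8,8a-octahydronaphthalene
Product: 13 (4aR,5S,6R,8aS)-5-ethenyl-4a,6,8a-trimethyloctahydronaphthalen-1(2H)-one
Conditions: undivided cell, graphite anode, Pt cathode, constant current (2.2 F/mol), n-Bu4NBF4 (0.1 M), MeCN–HFIP–H2O 8:1:1, 0 °C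
Reagents that add atoms: water, O
Why: Proposed new method: an anodic hydroxylative semipinacol (electron transfer, chemical step, electron transfer) in which the tetrasubstituted C4a=C5 alkene (numbering of 12), the only easily oxidised group, gives a radical cation, water adds to the less hindered C5 from the face opposite the axial 8a-methyl, the tertiary C4a radical is oxidised again to the cation, and the C5 methyl, now axial and parallel to the empty orbital on the 8a-methyl face, makes a suprafacial 1,2-shift driven by C=O formation and by loss of the 1,3-diaxial methyl/methyl contact, which sets C4a (cis-dimethyl, cis-decalin) while protons are reduced to H2 at the cathode; the closest known reaction types are the Meinwald/pinacol methyl shift of 1,2-dimethylcyclohexene oxide or its cis-diol and the radical-cation (anti-Markovnikov Wacker-type) hydration–oxidation of styrenes, neither of which has been shown on an unactivated ring-fusion alkene next to a quaternary carbon.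

Step 7
Reactants: 13 (4aR,5S,6R,8aS)-5-ethenyl-4a,6,8a-trimethyloctahydronaphthalen-1(2H)-one
Product: 15 (1S,2R,4aS,8aR)-2,4a,8a-trimethyl-5-oxodecahydronaphthalene-1-carboxylic acid, via bicyclic aldehyde 14 (not isolated)
Conditions: RuCl3·xH2O (2 mol %), NaIO4 (4.2 equiv), EtOAc–MeCN–H2O, rt
Reagents that add atoms: sodium periodate, [Na+].[O-]I(=O)(=O)=O
Why: Oxidative cleavage by RuO4 made in situ takes the only remaining C=C to the aldehyde and then the acid, and C1, although epimerisable at the aldehyde stage, already holds the favoured equatorial position trans to the C2 methyl.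

Step 8
Reactants: 15 (1S,2R,4aS,8aR)-2,4a,8a-trimethyl-5-oxodecahydronaphthalene-1-carboxylic acid
Product: 17 (1S,2R,4aS,8aR)-2,4a,8a-trimethyl-5-(trifluoromethylsulfonyloxy)-1,2,3,4,4a,7,8,8a-octahydronaphthalene-1-carboxylic acid, via dipotassium salt 16 (not isolated)
Conditions: KN(SiMe3)2 (2.2 equiv), THF, −78 °C; PhNTf2 (1.2 equiv), −78 → 0 °C; 1 M HCl work-up
Reagents that add atoms: N-phenylbis(trifluoromethanesulfonimide), O=S(=O)(N(c1ccccc1)S(=O)(=O)C(F)(F)F)C(F)(F)F
Why: In this enolate O-triflation the carboxylate is a spectator, the quaternary C4a lets the ketone enolise only towards C6, and no stereocentre is touched.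

Step 9
Reactants: 17 (1S,2R,4aS,8aR)-2,4a,8a-trimethyl-5-(trifluoromethylsulfonyloxy)-1,2,3,4,4a,7,8,8a-octahydronaphthalene-1-carboxylic acid; 18 5-bromo-2-methylpent-2-ene
Product: 20 (1S,2R,4aR,8aR)-2,4a,8a-trimethyl-5-(4-methylpent-3-en-1-yl)-1,2,3,4,4a,7,8,8a-octahydronaphthalene-1-carboxylic acid, via Grignard reagent 19 (not isolated)
Conditions: 18, Mg, THF, rt; then 17, Fe(acac)3 (10 mol %), THF–NMP, 19 (3 equiv), −30 → 0 °C; 1 M HCl work-up
Reagents that add atoms: none
Why: Iron-catalysed Kumada-type sp2–sp3 cross-coupling of an alkenyl triflate with a primary alkyl Grignard reagent outruns β-hydride elimination, the first equivalent of 19 only deprotonates the acid, and the resulting magnesium carboxylate is inert.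

Step 10
Reactants: 21 (S)-glycidol; 22 acetic anhydride
Product: 23 (R)-glycidyl acetate
Conditions: Et3N, DMAP (cat.), CH2Cl2, 0 °C
Reagents that add atoms: none
Why: This is a simple O-acylation in which the stereocentre is untouched and the descriptor changes from S to R only because the CIP ranking changes.

Step 11
Reactants: 20 (1S,2R,4aR,8aR)-2,4a,8a-trimethyl-5-(4-methylpent-3-en-1-yl)-1,2,3,4,4a,7,8,8a-octahydronaphthalene-1-carboxylic acid; 23 (R)-glycidyl acetate
Product: 24 (2S)-3-acetoxy-2-hydroxypropyl (1S,2R,4aR,8aR)-2,4a,8a-trimethyl-5-(4-methylpent-3-en-1-yl)-1,2,3,4,4a,7,8,8a-octahydronaphthalene-1-carboxylate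
Conditions: 23 (1.5 equiv), n-Bu4NBr (10 mol %), toluene, 80 °C
Reagents that add atoms: none
Why: Halide-catalysed SN2 opening of the terminal epoxide by the carboxylic acid occurs at the unsubstituted carbon, hindrance around the acyl carbon is irrelevant because the carboxylate oxygen is the nucleophile, and the untouched glycerol stereocentre becomes S.

## Compound list

1 | propanal | CCC=O | starting material
2 | pent-1-en-3-one (ethyl vinyl ketone) | CCC(=O)C=C | starting material
3 | (2R)-2-methyl-5-oxoheptanal | O=C[C@H](C)CCC(=O)CC | intermediate (not isolated)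
4 | (4R)-2,4-dimethylcyclohex-2-en-1-one | O=C1C(C)=C[C@H](C)CC1 | intermediate
5 | vinylmagnesium bromide | C=C[Mg]Br | starting material
6 | {[(3S,4R)-3-ethenyl-2,4-dimethylcyclohex-1-en-1-yl]oxy}trimethylsilane (vinyl trans to the 4-methyl) | C=C[C@H]1[C@H](C)CCC(O[Si](C)(C)C)=C1C | intermediate
7 | 2-(3-chloropropyl)-2-methyl-1,3-dioxolane (5-chloropentan-2-one ethylene ketal) | ClCCCC1(C)OCCO1 | starting material
8 | 2-(3-iodopropyl)-2-methyl-1,3-dioxolane | ICCCC1(C)OCCO1 | intermediate
9 | lithium (3S,4R)-3-ethenyl-2,4-dimethylcyclohex-1-en-1-olate | C=C[C@H]1[C@H](C)CCC([O-])=C1C.[Li+] | intermediate (not isolated)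
10 | (2R,3S,4R)-3-ethenyl-2,4-dimethyl-2-[3-(2-methyl-1,3-dioxolan-2-yl)propyl]cyclohexan-1-one | C=C[C@H]1[C@H](C)CCC(=O)[C@]1(C)CCCC2(C)OCCO2 | intermediate (not isolated)
11 | (2R,3S,4R)-3-ethenyl-2,4-dimethyl-2-(4-oxopentyl)cyclohexan-1-one (2-methyl cis to vinyl) | C=C[C@H]1[C@H](C)CCC(=O)[C@]1(C)CCCC(C)=O | intermediate
12 | (1S,2R,8aR)-1-ethenyl-2,5,8a-trimethyl-1,2,3,4,6,7,8,8a-octahydronaphthalene | C=C[C@H]1[C@H](C)CCC2=C(C)CCC[C@]12C | intermediate
13 | (4aR,5S,6R,8aS)-5-ethenyl-4a,6,8a-trimethyloctahydronaphthalen-1(2H)-one (cis-decalone, angular methyls cis) | C=C[C@H]1[C@H](C)CC[C@]2(C)C(=O)CCC[C@]12C | intermediate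
14 | (1S,2R,4aS,8aR)-2,4a,8a-trimethyl-5-oxodecahydronaphthalene-1-carbaldehyde | O=C[C@H]1[C@H](C)CC[C@]2(C)C(=O)CCC[C@]12C | intermediate (not isolated)
15 | (1S,2R,4aS,8aR)-2,4a,8a-trimethyl-5-oxodecahydronaphthalene-1-carboxylic acid | OC(=O)[C@H]1[C@H](C)CC[C@]2(C)C(=O)CCC[C@]12C | intermediate
16 | dipotassium carboxylate/C5-enolate of 15 | [K+].[K+].[O-]C(=O)[C@H]1[C@H](C)CC[C@]2(C)C([O-])=CCC[C@]12C | intermediate (not isolated)
17 | (1S,2R,4aS,8aR)-2,4a,8a-trimethyl-5-(trifluoromethylsulfonyloxy)-1,2,3,4,4a,7,8,8a-octahydronaphthalene-1-carboxylic acid | OC(=O)[C@H]1[C@H](C)CC[C@]2(C)C(OS(=O)(=O)C(F)(F)F)=CCC[C@]12C | intermediate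
18 | 5-bromo-2-methylpent-2-ene (homoprenyl bromide) | CC(C)=CCCBr | starting material
19 | (4-methylpent-3-en-1-yl)magnesium bromide | CC(C)=CCC[Mg]Br | intermediate (not isolated)
20 | (1S,2R,4aR,8aR)-2,4a,8a-trimethyl-5-(4-methylpent-3-en-1-yl)-1,2,3,4,4a,7,8,8a-octahydronaphthalene-1-carboxylic acid | OC(=O)[C@H]1[C@H](C)CC[C@]2(C)C(CCC=C(C)C)=CCC[C@]12C | intermediate
21 | (S)-glycidol | OC[C@H]1CO1 | starting material
22 | acetic anhydride | CC(=O)OC(C)=O | starting material
23 | (R)-glycidyl acetate | CC(=O)OC[C@H]1CO1 | intermediate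
24 | (2S)-3-acetoxy-2-hydroxypropyl (1S,2R,4aR,8aR)-2,4a,8a-trimethyl-5-(4-methylpent-3-en-1-yl)-1,2,3,4,4a,7,8,8a-octahydronaphthalene-1-carboxylate | CC(=O)OC[C@H](O)COC(=O)[C@H]1[C@H](C)CC[C@]2(C)C(CCC=C(C)C)=CCC[C@]12C | target

## Step count

- Total step count: 11.
- Longest linear sequence: 9 steps (1, 2, 4, 5, 6, 7, 8, 9, 11).

## Steps most likely to fail

**Step 6 (the proposed new step).** The radical cation may lose an allylic proton instead of taking up water. Water may add at C4a. In the hydroxy cation the ring carbon C6 may migrate instead of the methyl, which would give an acetyl-hydrindane. The fallback is closed-shell and uses known chemistry. It sets out from 12. Epoxidation with mCPBA/NaHCO3 in CH2Cl2 at 0 °C, from the face opposite the 8a-methyl, gives (1S,2R,8aR)-1-ethenyl-4a,5-epoxy-2,5,8a-trimethyldecahydronaphthalene (oxirane oxygen trans to the 8a-methyl) F3; the monosubstituted vinyl group is much less reactive. A Meinwald rearrangement with BF3·OEt2 in CH2Cl2 at −78 °C opens the C4a–O bond. The C5 methyl, anti to that bond, migrates as it does in the cis-1,2-dimethylcyclohexane-1,2-diol case. The fallback comes back to the route at 13.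

**Step 4.** SN2 alkylation of a hindered tetrasubstituted enolate with an unactivated iodide can be slow. Proton transfer, O-alkylation or eroded facial selectivity may then take over. The fallback replaces the SN2 bond formation by a Michael-type one and sets out from 6. Mukaiyama–Michael addition to acrolein (BF3·OEt2, CH2Cl2, −78 °C) gives 3-[(1R,2S,3R)-2-ethenyl-1,3-dimethyl-6-oxocyclohexyl]propanal F1. An aldehyde-selective Wittig reaction with the ylide from (1-methoxyethyl)triphenylphosphonium chloride (KOt-Bu, THF, 0 °C) gives (2R,3S,4R)-3-ethenyl-2-(4-methoxypent-3-en-1-yl)-2,4-dimethylcyclohexan-1-one F2. Hydrolysis of the enol ether with 1 M HCl/THF comes back to the route at 11.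

**Step 9.** The triflate sits next to a quaternary carbon and carries a free acid. Reduction or homocoupling may therefore outrun the iron-catalysed coupling. The fallback reverses the polarity of the coupling and sets out from 17. Miyaura borylation (B2pin2, Pd(dppf)Cl2, KOAc, dioxane, 80 °C) gives (1S,2R,4aR,8aR)-2,4a,8a-trimethyl-5-(4,4,5,5-tetramethyl-1,3,2-dioxaborolan-2-yl)-1,2,3,4,4a,7,8,8a-octahydronaphthalene-1-carboxylic acid F4. This is joined to bromide 18 in an alkyl-bromide Suzuki–Miyaura coupling (Pd(OAc)2, P(t-Bu)2Me, KOt-Bu, t-amyl alcohol, rt) and comes back to the route at 20.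

## Further compounds

F1 | step 4 | 3-[(1R,2S,3R)-2-ethenyl-1,3-dimethyl-6-oxocyclohexyl]propanal | C=C[C@H]1[C@H](C)CCC(=O)[C@]1(C)CCC=O
F2 | step 4 | (2R,3S,4R)-3-ethenyl-2-(4-methoxypent-3-en-1-yl)-2,4-dimethylcyclohexan-1-one (E/Z mixture at the enol ether) | C=C[C@H]1[C@H](C)CCC(=O)[C@]1(C)CCC=C(C)OC
F3 | step 6 | (1S,2R,8aR)-1-ethenyl-4a,5-epoxy-2,5,8a-trimethyldecahydronaphthalene (oxirane oxygen trans to the 8a-methyl) | C=C[C@H]1[C@H](C)CC[C@@]2(O3)[C@@]3(C)CCC[C@]12C
F4 | step 9 | (1S,2R,4aR,8aR)-2,4a,8a-trimethyl-5-(4,4,5,5-tetramethyl-1,3,2-dioxaborolan-2-yl)-1,2,3,4,4a,7,8,8a-octahydronaphthalene-1-carboxylic acid | OC(=O)[C@H]1[C@H](C)CC[C@]2(C)C(B3OC(C)(C)C(C)(C)O3)=CCC[C@]12C
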